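## Retrosynthetic overview

1. Feature: the only ring is the benzene ring C1–C6 (C1 chain, C2 H, C3 OH, C4 H, C5 OH, C6 OAc). The run C2–C5 (H, O, H, O) is an acetoacetate pattern. C1 and C6 are neighbours that can both come from one alkyne.
2. Last disconnection: C6–OAc ⇒ C6–C(O)CH3. The acetyl group is a latent acetate, unmasked by an aryl-migrating Baeyer–Villiger oxidation on the bis-silyl ether.
3. Key disconnection: bonds C1–C2 and C5–C6 ⇒ alkynyl methyl ketone (C1, C6, chain, acetyl) plus 1-methoxy-1,3-bis(trimethylsilyloxy)butadiene (C2–C5), joined by Diels–Alder reaction and aromatisation.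
4. The ynone comes from linoleyl alcohol (both Z alkenes are bought) by oxidation, one-carbon alkyne homologation and acetylation. The diene comes from methyl acetoacetate by double silylation.
5. Ring order: one ring only, closed in the key step. The target has no stereocentre, and the two Z alkenes are carried through unchanged.

Key step: step 6

Assumption: the enol-ether geometries drawn for 10, 11 and 12 are taken as the ones formed. They have no bearing on the route, because these double bonds end inside the aromatic ring. All compounds holding the skipped diene are handled under argon.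

## Route

Step 1
Reactants: 1 linoleyl alcohol, (9Z,12Z)-octadeca-9,12-dien-1-ol
Product: 2 (9Z,12Z)-octadeca-9,12-dienal
Conditions: TEMPO (0.1 equiv), PhI(OAc)2 (1.1 equiv), CH2Cl2, 0 °C → rt; aq. Na2S2O3/NaHCO3 wash
Reagents that add atoms: none
Why: Oxoammonium-mediated alcohol oxidation (TEMPO with PhI(OAc)2 as terminal oxidant) stops at the aldehyde in the absence of water and leaves the isolated Z alkenes and the doubly allylic CH2 group untouched.

Step 2
Reactants: 2 (9Z,12Z)-octadeca-9,12-dienal; 3 dimethyl (1-diazo-2-oxopropyl)phosphonate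
Product: 4 (10Z,13Z)-nonadeca-10,13-dien-1-yne
Conditions: 3 (1.3 equiv), K2CO3 (2 equiv), MeOH, 0 °C → rt
Reagents that add atoms: dimethyl (1-diazo-2-oxopropyl)phosphonate (3), COP(=O)(OC)C(=[N+]=[N-])C(C)=O
Why: Seyferth–Gilbert homologation in its Ohira–Bestmann variant: methanolysis of 3 frees the diazomethylphosphonate anion, which adds to the aldehyde, and phosphate elimination, loss of N2 and a 1,2-hydrogen shift give the terminal alkyne under a base too weak to bring the skipped diene into conjugation.

Step 3
Reactants: 4 (10Z,13Z)-nonadeca-10,13-dien-1-yne; 5 N-methoxy-N-methylacetamide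
Product: 8 (12Z,15Z)-henicosa-12,15-dien-3-yn-2-one, via lithium acetylide 6 (not isolated), via tetrahedral lithium adduct 7 (not isolated)
Conditions: n-BuLi (1.0 equiv), THF, −78 °C; 5 (1.3 equiv), −78 → −20 °C; cannulated into cold 1 M aq. HCl
Reagents that add atoms: N-methoxy-N-methylacetamide (5), CON(C)C(C)=O
Why: Weinreb ketone synthesis on a lithium acetylide: n-BuLi at −78 °C removes only the alkyne C–H, chelated adduct 7 holds until the quench so that no second addition takes place, and the inverse acidic quench keeps the freed N,O-dimethylhydroxylamine protonated so that it cannot add to the ynone.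

Step 4
Reactants: 9 methyl acetoacetate
Product: 10 methyl (E)-3-(trimethylsilyloxy)but-2-enoate (the Z isomer serves equally)
Conditions: TMSCl (1.2 equiv), Et3N (1.3 equiv), hexane, rt; filtration, distillation
Reagents that add atoms: chlorotrimethylsilane, C[Si](C)(C)Cl
Why: Soft enolisation and O-silylation of a β-keto ester with Et3N/TMSCl is a standard silyl enol ether synthesis, driven by precipitation of the ammonium salt.

Step 5
Reactants: 10 methyl (E)-3-(trimethylsilyloxy)but-2-enoate
Product: 12 (1Z)-1-methoxy-1,3-bis(trimethylsilyloxy)buta-1,3-diene, via lithium dienolate 11 (not isolated)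
Conditions: LiN(i-Pr)2 (LDA, commercial solution, 1.1 equiv), THF, −78 °C; TMSCl (1.2 equiv), −78 → 0 °C; hexane, filtration, used without chromatography
Reagents that add atoms: chlorotrimethylsilane, C[Si](C)(C)Cl
Why: Silyl ketene acetal formation: LDA removes a γ-proton of the β-silyloxy enoate to give extended enolate 11, which the hard electrophile TMSCl traps at oxygen.

Step 6
Reactants: 8 (12Z,15Z)-henicosa-12,15-dien-3-yn-2-one; 12 (1Z)-1-methoxy-1,3-bis(trimethylsilyloxy)buta-1,3-diene
Product: 14 1-{2,4-dihydroxy-6-[(8Z,11Z)-heptadeca-8,11-dien-1-yl]phenyl}ethanone, via cyclohexadiene cycloadduct 13 (not isolated)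
Conditions: 12 (3 equiv), BHT (cat.), toluene, sealed tube, Ar, 110 °C, no Lewis acid; then aq. HCl (cat.), THF, rt
Reagents that add atoms: (1Z)-1-methoxy-1,3-bis(trimethylsilyloxy)buta-1,3-diene (12), CO/C(O[Si](C)(C)C)=C/C(O[Si](C)(C)C)=C
Why: The HOMO of 12 is largest at its CH2 terminus, which all three oxygen donors push, and the LUMO of 8 is largest at the chain-bearing β-alkyne carbon, so the normal-electron-demand (4+2) cycloaddition is strongly asynchronous, with the C2–C1 bond leading and the ketene acetal carbon then closing the C5–C6 bond onto the acetyl-bearing carbon. The closest known reaction type is the Diels–Alder reaction and aromatisation of 1-alkoxy-1,3-bis(silyloxy)butadienes and related 1,1,3-trioxygenated dienes with acetylenic esters and ketones, which gives 6-substituted 2,4-dihydroxyaryl carbonyl compounds. The one ring, the six-membered carbocycle C1–C6, is closed in a bimolecular (4+2) mode from two open-chain partners, and cyclohexa-1,4-diene 13 becomes aromatic on acidic work-up, when Si–O cleavage at the mixed ketal carbon C5 expels methanol and the resulting dienone tautomerises. No stereocentre remains, since the single one of 13 (C5, racemic) and the enol-ether geometry of 12 vanish on aromatisation, and both Z alkenes are spectators. The step needs regioselectivity (chain next to C2–H, acetyl next to C5–OH), which this polarity match secures, and chemoselectivity for the conjugated triple bond over the two isolated alkenes and the ketone carbonyl, which is secured by working thermally, because a Lewis acid would divert the diene to carbonyl addition and a (3+3) closure.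

Step 7
Reactants: 14 1-{2,4-dihydroxy-6-[(8Z,11Z)-heptadeca-8,11-dien-1-yl]phenyl}ethanone
Product: 15 1-{2,4-bis(tert-butyldimethylsilyloxy)-6-[(8Z,11Z)-heptadeca-8,11-dien-1-yl]phenyl}ethanone
Conditions: TBSCl (3 equiv), imidazole (6 equiv), DMAP (cat.), DMF, rt → 40 °C
Reagents that add atoms: tert-butyldimethylsilyl chloride, CC(C)(C)[Si](C)(C)Cl
Why: Imidazole-promoted silyl ether formation, in which the free C3–OH reacts first and the hydrogen-bonded C5–OH follows with excess reagent, DMAP and gentle warming, and masking both phenols keeps them from oxidation and from binding SnCl4 in step 8.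

Step 8
Reactants: 15 1-{2,4-bis(tert-butyldimethylsilyloxy)-6-[(8Z,11Z)-heptadeca-8,11-dien-1-yl]phenyl}ethanone
Product: 16 2,4-bis(tert-butyldimethylsilyloxy)-6-[(8Z,11Z)-heptadeca-8,11-dien-1-yl]phenyl acetate
Conditions: (Me3SiO)2 (3 equiv, handled in solution), SnCl4 (0.25 equiv), trans-N,N'-bis(p-toluenesulfonyl)cyclohexane-1,2-diamine (0.25 equiv), MS 4 Å, CH2Cl2, −20 °C → rt
Reagents that add atoms: bis(trimethylsilyl) peroxide, C[Si](C)(C)OO[Si](C)(C)C
Why: Baeyer–Villiger oxidation in the bis(trimethylsilyl) peroxide/SnCl4 variant: the silyl peroxide adds only to the Lewis-acid-activated carbonyl group and offers no electrophilic peracid oxygen, so the Z alkenes are not epoxidised, and the electron-rich, twisted aryl group migrates in preference to methyl, which places the new oxygen between C6 and the acetyl carbon.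

Step 9
Reactants: 16 2,4-bis(tert-butyldimethylsilyloxy)-6-[(8Z,11Z)-heptadeca-8,11-dien-1-yl]phenyl acetate
Product: 17 ardisiphenol C, 2,4-dihydroxy-6-[(8Z,11Z)-heptadeca-8,11-dien-1-yl]phenyl acetate
Conditions: HF·pyridine, pyridine, THF, 0 °C, plastic vessel; excess HF quenched with Me3SiOMe, no basic wash
Reagents that add atoms: none
Why: Fluoride-driven Si–O cleavage under mildly acidic, non-nucleophilic conditions frees both phenols without building up phenoxide, which keeps the aryl acetate in place and holds back its shift to the neighbouring C5 oxygen.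

## Compound list

1 | linoleyl alcohol, (9Z,12Z)-octadeca-9,12-dien-1-ol | CCCCC/C=C\C/C=C\CCCCCCCCO | starting material
2 | (9Z,12Z)-octadeca-9,12-dienal | CCCCC/C=C\C/C=C\CCCCCCCC=O | intermediate
3 | dimethyl (1-diazo-2-oxopropyl)phosphonate | COP(=O)(OC)C(=[N+]=[N-])C(C)=O | starting material
4 | (10Z,13Z)-nonadeca-10,13-dien-1-yne | CCCCC/C=C\C/C=C\CCCCCCCC#C | intermediate
5 | N-methoxy-N-methylacetamide | CON(C)C(C)=O | starting material
6 | lithium (10Z,13Z)-nonadeca-10,13-dien-1-yn-1-ide | CCCCC/C=C\C/C=C\CCCCCCCC#[C-].[Li+] | intermediate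
7 | lithium (12Z,15Z)-2-[methoxy(methyl)amino]henicosa-12,15-dien-3-yn-2-olate (racemic) | CCCCC/C=C\C/C=C\CCCCCCCC#CC(C)([O-])N(C)OC.[Li+] | intermediate
8 | (12Z,15Z)-henicosa-12,15-dien-3-yn-2-one | CCCCC/C=C\C/C=C\CCCCCCCC#CC(C)=O | intermediate
9 | methyl acetoacetate | COC(=O)CC(C)=O | starting material
10 | methyl (E)-3-(trimethylsilyloxy)but-2-enoate | COC(=O)/C=C(\C)O[Si](C)(C)C | intermediate
11 | lithium 1-methoxy-3-(trimethylsilyloxy)buta-1,3-dien-1-olate (O–Li cis to C3) | CO/C([O-])=C/C(=C)O[Si](C)(C)C.[Li+] | intermediate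
12 | (1Z)-1-methoxy-1,3-bis(trimethylsilyloxy)buta-1,3-diene | CO/C(O[Si](C)(C)C)=C/C(O[Si](C)(C)C)=C | intermediate
13 | 1-{2-[(8Z,11Z)-heptadeca-8,11-dien-1-yl]-6-methoxy-4,6-bis(trimethylsilyloxy)cyclohexa-1,4-dien-1-yl}ethanone (racemic at C6 of the cyclohexadiene) | CCCCC/C=C\C/C=C\CCCCCCCC1=C(C(C)=O)C(OC)(O[Si](C)(C)C)C=C(O[Si](C)(C)C)C1 | intermediate
14 | 1-{2,4-dihydroxy-6-[(8Z,11Z)-heptadeca-8,11-dien-1-yl]phenyl}ethanone | CCCCC/C=C\C/C=C\CCCCCCCc1cc(O)cc(O)c1C(C)=O | intermediate
15 | 1-{2,4-bis(tert-butyldimethylsilyloxy)-6-[(8Z,11Z)-heptadeca-8,11-dien-1-yl]phenyl}ethanone | CCCCC/C=C\C/C=C\CCCCCCCc1cc(O[Si](C)(C)C(C)(C)C)cc(O[Si](C)(C)C(C)(C)C)c1C(C)=O | intermediate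
16 | 2,4-bis(tert-butyldimethylsilyloxy)-6-[(8Z,11Z)-heptadeca-8,11-dien-1-yl]phenyl acetate | CCCCC/C=C\C/C=C\CCCCCCCc1cc(O[Si](C)(C)C(C)(C)C)cc(O[Si](C)(C)C(C)(C)C)c1OC(C)=O | intermediate
17 | ardisiphenol C, 2,4-dihydroxy-6-[(8Z,11Z)-heptadeca-8,11-dien-1-yl]phenyl acetate | CCCCC/C=C\C/C=C\CCCCCCCc1cc(O)cc(O)c1OC(C)=O | target

## Step count and risks

Total step count: 9. The longest linear sequence has 7 steps (1, 2, 3, 6, 7, 8, 9). The diene branch (steps 4 and 5) joins at step 6.

**Step 6.**
- What may go wrong: the acyclic ketene-acetal diene may decay, by silyl migration or by protonation from the enolisable acetyl group, faster than it adds to the β-alkyl-substituted triple bond.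
- A second failure mode is that silyl transfer follows the first C–C bond instead of ring closure. The material then stays open-chain and closes through the ketone carbonyl on work-up.
- The fallback runs from 8 back to 14. It replaces elimination-driven aromatisation by an Alder–Rickert sequence (cycloaddition, then cycloreversion) with a ring-locked diene that holds no ketene acetal.
- Dimedone is bis-silylated (TMSOTf, Et3N, Et2O, 0 °C) to 5,5-dimethyl-1,3-bis(trimethylsilyloxy)cyclohexa-1,3-diene F1.
- Heating 8 with F1 neat at about 140 °C under argon should give 1-{3-[(8Z,11Z)-heptadeca-8,11-dien-1-yl]-8,8-dimethyl-1,5-bis(trimethylsilyloxy)bicyclo[2.2.2]octa-2,5-dien-2-yl}ethanone F2. Here the unsubstituted diene terminus has bonded to the chain-bearing carbon by the same polarity match.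
- At this temperature the bridge leaves by retro-Diels–Alder reaction to give 1-{2-[(8Z,11Z)-heptadeca-8,11-dien-1-yl]-4,6-bis(trimethylsilyloxy)phenyl}ethanone F3. Dilute HCl in THF then gives 14.

**Step 8.**
- What may go wrong: peroxide addition to the carbonyl group, crowded by the silyloxy group and the C17 chain, may be slow. Lewis-acid-induced loss of the chelating ortho silyl group, or electrophilic oxygenation of the activated ring positions, may then win.
- The fallback runs from 15 back to 16. It replaces the oxygen insertion by a benzylic hydroperoxide (Hock-type) rearrangement.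
- MeLi/CeCl3 (THF, −78 °C) adds to 15 to give 2-{2,4-bis(tert-butyldimethylsilyloxy)-6-[(8Z,11Z)-heptadeca-8,11-dien-1-yl]phenyl}propan-2-ol F4.
- H2O2 with an acid promoter (BF3·OEt2 or TsOH, CH2Cl2/THF, 0 °C) exchanges OH for OOH through the strongly stabilised benzylic cation. This gives 2-{2,4-bis(tert-butyldimethylsilyloxy)-6-[(8Z,11Z)-heptadeca-8,11-dien-1-yl]phenyl}propan-2-yl hydroperoxide F5, which is not isolated.
- Aryl shift to oxygen and hydrolysis then give 2,4-bis(tert-butyldimethylsilyloxy)-6-[(8Z,11Z)-heptadeca-8,11-dien-1-yl]phenol F6.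
- F6 is acetylated at once (Ac2O, pyridine, 0 °C), before silyl migration between the neighbouring oxygens can set in, to give 16. H2O2 under acid without a carboxylic acid does not epoxidise the alkenes.

**Step 9.**
- What may go wrong: slow cleavage of the hindered C5 silyl ether prolongs the exposure. The acetyl group may then wander from the C6 oxygen to the freed C5 oxygen or be lost by solvolysis.
- The fallback runs from 14 to 17. It drops the separate deprotection by using silyl groups that leave on aqueous work-up.
- Compound 14 is silylated (TMSCl, Et3N, CH2Cl2; filtered and concentrated, not purified) to the bis(trimethylsilyl) ether F3 already described.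
- Baeyer–Villiger oxidation in a silylating medium ((Me3SiO)2, TMSOTf cat., CH2Cl2, −40 °C) should give 2-[(8Z,11Z)-heptadeca-8,11-dien-1-yl]-4,6-bis(trimethylsilyloxy)phenyl acetate F7.
- A short work-up with cold dilute citric acid in THF/water then gives 17 without fluoride or base.

## Further compounds

F1 | step 6 | 5,5-dimethyl-1,3-bis(trimethylsilyloxy)cyclohexa-1,3-diene | CC1(C)CC(O[Si](C)(C)C)=CC(O[Si](C)(C)C)=C1
F2 | step 6 | 1-{3-[(8Z,11Z)-heptadeca-8,11-dien-1-yl]-8,8-dimethyl-1,5-bis(trimethylsilyloxy)bicyclo[2.2.2]octa-2,5-dien-2-yl}ethanone (racemic, bridgeheads fixed by the bicycle) | CCCCC/C=C\C/C=C\CCCCCCCC1=C(C(C)=O)C2(O[Si](C)(C)C)C=C(O[Si](C)(C)C)C1C(C)(C)C2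
F3 | step 6 | 1-{2-[(8Z,11Z)-heptadeca-8,11-dien-1-yl]-4,6-bis(trimethylsilyloxy)phenyl}ethanone | CCCCC/C=C\C/C=C\CCCCCCCc1cc(O[Si](C)(C)C)cc(O[Si](C)(C)C)c1C(C)=O
F4 | step 8 | 2-{2,4-bis(tert-butyldimethylsilyloxy)-6-[(8Z,11Z)-heptadeca-8,11-dien-1-yl]phenyl}propan-2-ol | CCCCC/C=C\C/C=C\CCCCCCCc1cc(O[Si](C)(C)C(C)(C)C)cc(O[Si](C)(C)C(C)(C)C)c1C(C)(C)O
F5 | step 8 | 2-{2,4-bis(tert-butyldimethylsilyloxy)-6-[(8Z,11Z)-heptadeca-8,11-dien-1-yl]phenyl}propan-2-yl hydroperoxide | CCCCC/C=C\C/C=C\CCCCCCCc1cc(O[Si](C)(C)C(C)(C)C)cc(O[Si](C)(C)C(C)(C)C)c1C(C)(C)OO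
F6 | step 8 | 2,4-bis(tert-butyldimethylsilyloxy)-6-[(8Z,11Z)-heptadeca-8,11-dien-1-yl]phenol | CCCCC/C=C\C/C=C\CCCCCCCc1cc(O[Si](C)(C)C(C)(C)C)cc(O[Si](C)(C)C(C)(C)C)c1O
F7 | step 9 | 2-[(8Z,11Z)-heptadeca-8,11-dien-1-yl]-4,6-bis(trimethylsilyloxy)phenyl acetate | CCCCC/C=C\C/C=C\CCCCCCCc1cc(O[Si](C)(C)C)cc(O[Si](C)(C)C)c1OC(C)=O
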